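The runs are calculated with made-up constants; the scatter is artificial.

The leftover of partner is what Saturday's charge is to be judged by. Each substrate takes two partners to reach bis adduct, and whatever partner stands beyond that meets the fork.

| flask | substrate | partner | remark | time |
|---|---|---|---|---|
| amber | 0.020 M | 0.021 M | run made earlier |  |
| ochre | 0.020 M | 0.11 M | run made earlier |  |
| Saturday's | 0.020 M | 0.0800 M |  | 6.0 d |
| Tuesday's | 0.020 M | 0.0160 M |  | 6.0 d |

| run | time / d | triple product / % |
|---|---|---|
| amber | 0.833 | 3 |
| amber | 2.00 | 1 |
| amber | 4.00 | 3 |
| amber | 6.00 | 2 |
| ochre | 0.833 | 39 |
| ochre | 2.00 | 55 |
| ochre | 4.00 | 55 |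
| ochre | 6.00 | 54 |

(each reading ± 2 percentage points)

- percentages count the substrate that a species holds: one side product B counts as two
- steps thought possible: substrate + mono adduct -> side product B; bis adduct -> side product A; partner + bis adduct -> triple product; substrate + partner -> mono adduct; partner -> decomposition product; partner + mono adduct -> bis adduct

- which of these holds the largest part of the substrate at the end of Saturday's (substrate / triple product / mono adduct / bis adduct)
- which of these holds the largest part of the substrate at the end of Tuesday's (substrate / triple product / mono adduct / bis adduct)
- final triple product in Saturday's, as a percentage of the substrate charged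

Bis adduct either takes partner to triple product or falls by itself to side product A. My reckoning freezes partner at the leftover, the charge less two per substrate, as a pseudo-first-order view. The ochre leftover is 0.0700 M, and its plateau reads 54.7%. Taking the rest as side product A gives 0.0580 M, the partner concentration at which bis adduct splits evenly. This is a reading, with the scatter of the plateau in it. The triple share is then [partner]/([partner] + 0.0580 M).

In amber the subtraction gives −0.0190 M, and triple product reads 2%. Saturday's leftover is 0.0400 M, so the reckoning gives 40.8%, less than the ochre plateau. Triple product should lead the four asked. The charge stays if that share will do; a larger share asks for more partner. The time stays too, since ochre reads 55% at 2.00 d and 54% at 6.00 d. Tuesday's charge of 0.0160 M lies below the substrate's 0.020 M, so 20.0% of Tuesday's substrate has no partner to take. This reckoning does not say which species leads in Tuesday's flask.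

The forecast names triple product at 35% for Saturday's and substrate for Tuesday's, holding that “The triple product needs three partner additions, so its yield should depend steeply on partner”. Its figure stands 5.8 percentage points below the reckoning here.

Saturday's ends at 43.0% triple product, leading the four asked. Tuesday's ends with substrate at 42.1%.

    substrate + mono adduct → side product B (k = 0.300 M⁻¹ h⁻¹)
    bis adduct → side product A (k = 0.0470 h⁻¹)
    partner + bis adduct → triple product (k = 0.840 M⁻¹ h⁻¹)
    substrate + partner → mono adduct (k = 1.80 M⁻¹ h⁻¹)
    partner → decomposition product (k = 8.70 × 10⁻⁵ h⁻¹)
    partner + mono adduct → bis adduct (k = 4.50 M⁻¹ h⁻¹)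

Saturday's holds 43.0% as triple product and 55.4% as side product A, and that ratio times 0.0580 M implies 0.0450 M of partner. The partner still standing at 6.00 d is 0.0314 M, 39.3% of its charge. A neighbouring flask, Saturday's with 0.14 M of partner, has a leftover of 0.100 M, so the share reckons to 63.3%. That flask gives 63.7% triple product and 35.6% side product A.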